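**Plan**
- Retrosynthesis: one operation cuts C1–Br, C4–OH and the C5–C10 bond shared by rings A and B, giving (6S,7R)-germacra-1(10)E,4E-dien-6-yl acetate. Then C4=C5 is masked as an epoxide, C11=C12 is restored, and C6–C7 is cut to open-chain 12-chloro-2,3-epoxyfarnesal, which goes back to (E,E)-farnesol.
- Enabling feature: along C1–C10–C5–C4 of ring A the pairs Br/C5 and C10/OH are antiperiplanar (equatorial Br, trans ring fusion, equatorial OH, both methyl groups axial). This is the imprint of two anti additions across the C1=C10 and C4=C5 alkenes of an (E,E)-cyclodeca-1,5-diene in which C10 and C5 face each other across the ring.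
- Forward order: oxirane as a temporary ring (step 1), ten-membered carbocycle by C6–C7 closure (step 5), oxirane oxygen removed (step 8). Ring A, and ring B with it, then forms last through the transannular C5–C10 bond.
- Stereochemistry: D-(−)-tartrate sets the epoxide (C4, C5), which relays to C6 and C7 in the ring closure and is then deleted. The C6 acetate selects the reacting crown conformer, and alkene geometry plus anti addition set C1, C10, C5 and C4.

Key step: step 9

Numbering: eudesmane/germacrane numbers (ring C1–C10, C14 on C10, C15 on C4, isopropyl C11–C13 on C7) are used for all carbons; farnesane locants appear only inside the names of open-chain compounds (farnesane C1, C2, C3, C10 = C6, C5, C4, C7).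
Assumption: the closure in step 5 is taken to place the C6 hydroxyl syn to the epoxide oxygen and cis to the C7 isopropenyl group, as argued at that step; the choice of D-(−)-tartrate rests on this sense of relay.

Step 1
Reactants: 1 (2E,6E)-farnesol
Product: 2 (2R,3R)-2,3-epoxyfarnesol (trans-epoxide at the former allylic alkene, the 6E and terminal alkenes intact)
Conditions: Ti(OiPr)4 (cat.), D-(−)-diethyl tartrate (cat.), t-BuOOH, 4 Å MS, CH2Cl2, −20 °C
Reagents that add atoms: tert-butyl hydroperoxide, CC(C)(C)OO
Why: Katsuki–Sharpless asymmetric epoxidation touches only the alkene of the allylic alcohol, and with the D-(−)-tartrate ligand the empirical face rule predicts the (2R,3R)-epoxide, which sets C5 and C4 and is the only external source of chirality in the route.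

Step 2
Reactants: 2 (2R,3R)-2,3-epoxyfarnesol
Product: 3 (2R,3R,6E,10E)-2,3-epoxy-3,7,11-trimethyldodeca-6,10-diene-1,12-diol
Conditions: SeO2 (cat.), t-BuOOH, salicylic acid (cat.), CH2Cl2, 0 °C to rt
Reagents that add atoms: tert-butyl hydroperoxide, CC(C)(C)OO
Why: Riley allylic oxidation in its catalytic SeO2/t-BuOOH form (ene reaction then [2,3]-sigmatropic shift) prefers the terminal, most electron-rich and least hindered isopropylidene group and oxidises its (E)-methyl group, so the primary (E)-allylic alcohol forms without touching a stereocentre.

Step 3
Reactants: 3 (2R,3R,6E,10E)-2,3-epoxy-3,7,11-trimethyldodeca-6,10-diene-1,12-diol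
Product: 4 (2R,3R,6E,10E)-12-chloro-2,3-epoxy-3,7,11-trimethyldodeca-6,10-dien-1-ol
Conditions: NCS, Me2S, CH2Cl2, −20 to 0 °C; aqueous work-up
Reagents that add atoms: N-chlorosuccinimide, O=C1CCC(=O)N1Cl
Why: Corey–Kim halogenation is selective because only the alkoxysulfonium salt of the allylic alcohol is displaced by chloride (SN2, alkene geometry kept), while that of the epoxy alcohol returns the alcohol on aqueous work-up.

Step 4
Reactants: 4 (2R,3R,6E,10E)-12-chloro-2,3-epoxy-3,7,11-trimethyldodeca-6,10-dien-1-ol
Product: 5 (2S,3R,6E,10E)-12-chloro-2,3-epoxy-3,7,11-trimethyldodeca-6,10-dienal (same spatial arrangement, the C2 descriptor changes by priority only)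
Conditions: TEMPO (cat.), PhI(OAc)2, CH2Cl2, rt
Reagents that add atoms: none
Why: Oxoammonium (TEMPO/PhI(OAc)2) oxidation of a primary alcohol stops at the aldehyde under nearly neutral conditions that spare the epoxide, the allylic chloride and the trisubstituted alkenes, and the epoxide carbon C5 cannot epimerise.

Step 5
Reactants: 5 (2S,3R,6E,10E)-12-chloro-2,3-epoxy-3,7,11-trimethyldodeca-6,10-dienal
Product: 7 (4R,5R,6S,7R)-4,5-epoxygermacra-1(10)E,11-dien-6-ol (ten-membered carbocycle; trans-4,5-epoxide, 6-OH and 7-isopropenyl cis), via allyl(ethyl)zinc aldehyde 6 (not isolated)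
Conditions: PdCl2(PPh3)2 (cat.), Et2Zn, N,N-dimethylacetamide, rt, slow addition of 5 (high dilution); aq NH4Cl
Reagents that add atoms: none
Why: Intramolecular palladium-catalysed umpolung allylation (Tamaru type, a Barbier-like relative of the Nozaki–Hiyama–Kishi closure): zerovalent palladium ionises the allylic chloride, Et2Zn converts the π-allyl complex into the nucleophilic allylzinc 6, and this adds through its γ-carbon C7 to the aldehyde in a closed Zimmerman–Traxler chair under high dilution, where the trans-epoxide, whose C4 methyl is cis to the formyl group, holds C6–H against that methyl with zinc bridging both oxygens so that C7 can arrive only from the ring interior (6S, hydroxyl syn to the epoxide oxygen), and the fluxional allylzinc is expected to react through the form that lets the C8 tether leave the chair axially, which places the isopropenyl group cis to the hydroxyl (7R).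

Step 6
Reactants: 7 (4R,5R,6S,7R)-4,5-epoxygermacra-1(10)E,11-dien-6-ol
Product: 8 (4R,5R,6S,7R)-4,5-epoxygermacr-1(10)E-en-6-ol (7-isopropyl)
Conditions: H2 (1 atm), RhCl(PPh3)3 (cat.), toluene/EtOH, rt
Reagents that add atoms: none
Why: Homogeneous hydrogenation with RhCl(PPh3)3 discriminates by alkene substitution, so the 1,1-disubstituted isopropenyl group is saturated while the trisubstituted C1=C10 alkene stays and C4=C5 is masked as the epoxide, and no stereocentre is created since C11 carries two methyl groups.

Step 7
Reactants: 8 (4R,5R,6S,7R)-4,5-epoxygermacr-1(10)E-en-6-ol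
Product: 9 (4R,5R,6S,7R)-4,5-epoxygermacr-1(10)E-en-6-yl acetate
Conditions: Ac2O, DMAP (cat.), pyridine, rt
Reagents that add atoms: acetic anhydride, CC(=O)OC(C)=O
Why: DMAP-catalysed acylation esterifies the hindered secondary alcohol with retention at C6 and installs the acetate that later steers the key step.

Step 8
Reactants: 9 (4R,5R,6S,7R)-4,5-epoxygermacr-1(10)E-en-6-yl acetate
Product: 10 (6S,7R)-germacra-1(10)E,4E-dien-6-yl acetate
Conditions: WCl6, n-BuLi, THF, −78 °C to rt; then 9, 0 °C to rt; work-up and chromatography below 30 °C
Reagents that add atoms: none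
Why: Sharpless–Umbreit deoxygenation: the tungsten tetrachloride made in the flask binds the epoxide oxygen, which points to the outside of the ring, and removes it by a stereoretentive syn-elimination, so the trans-epoxide should return the (E)-C4=C5 alkene while the ester and the C1=C10 alkene are tolerated and the low temperature keeps the 1,5-diene from Cope rearrangement.

Step 9
Reactants: 10 (6S,7R)-germacra-1(10)E,4E-dien-6-yl acetate
Product: 11 austradiol acetate, (1R,4R,5S,6S,7R,10R)-1-bromo-4-hydroxyeudesman-6-yl acetate
Conditions: NBS, acetone/H2O, 0 °C, dark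
Reagents that add atoms: N-bromosuccinimide, O=C1CCC(=O)N1Br; water, O
Why: NBS delivers Br+ to the exposed outer face of the C1=C10 alkene, the developing tertiary cation at C10 is attacked across the ring by C5 of the C4=C5 alkene only about 3 Å away, and the resulting tertiary C4 cation is captured by water on its outer face, possibly relayed by the carbonyl oxygen of the neighbouring equatorial C6 acetate through a six-membered acetoxonium ion that water reopens. The closest known reaction type is the halonium- or proton-induced transannular cyclisation of (E,E)-germacra-1(10),4-dienes to trans-eudesmanes, which is also the presumed biosynthesis of the brominated selinanes. The single new C5–C10 bond divides the ten-membered ring into both six-membered rings: ring A (C10, C1, C2, C3, C4, C5) closes in the 6-endo mode with respect to both alkenes and ring B in the 6-exo mode, through a chair–chair transition state with crossed alkenes. C1 and C10 follow from anti addition of Br and C5 across the (E)-C1=C10 alkene (equatorial Br, axial C10 methyl), and C5 and C4 from anti addition of C10 and oxygen across the (E)-C4=C5 alkene (trans ring fusion, equatorial OH, axial C4 methyl). Which of the two crown conformers reacts, and hence the absolute sense at all four centres, is fixed by C6: allylic 1,3-strain with the C4 methyl keeps C6–H eclipsed with the alkene and the acetate equatorial, whereas the other crown would put the acetate syn-axial to both methyl groups, a larger penalty than the axial isopropyl group that the reacting crown accepts. The step needs site selectivity for C1=C10 over C4=C5, secured by the inductive deactivation of C4=C5 by its allylic acetate, and water capture instead of proton loss, favoured by the aqueous medium and by acetate assistance.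

**Compound list**
1 | (2E,6E)-farnesol | CC(C)=CCC/C(C)=C/CC/C(C)=C/CO | starting material
2 | (2R,3R)-2,3-epoxyfarnesol | CC(C)=CCC/C(C)=C/CC[C@@]1(C)O[C@@H]1CO | intermediate
3 | (2R,3R,6E,10E)-2,3-epoxy-3,7,11-trimethyldodeca-6,10-diene-1,12-diol | OC/C(C)=C/CC/C(C)=C/CC[C@@]1(C)O[C@@H]1CO | intermediate
4 | (2R,3R,6E,10E)-12-chloro-2,3-epoxy-3,7,11-trimethyldodeca-6,10-dien-1-ol | ClC/C(C)=C/CC/C(C)=C/CC[C@@]1(C)O[C@@H]1CO | intermediate
5 | (2S,3R,6E,10E)-12-chloro-2,3-epoxy-3,7,11-trimethyldodeca-6,10-dienal | ClC/C(C)=C/CC/C(C)=C/CC[C@@]1(C)O[C@@H]1C=O | intermediate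
6 | allyl(ethyl)zinc aldehyde (C12–ZnEt form of 5, fluxional, not isolated) | CC[Zn]C/C(C)=C/CC/C(C)=C/CC[C@@]1(C)O[C@@H]1C=O | intermediate
7 | (4R,5R,6S,7R)-4,5-epoxygermacra-1(10)E,11-dien-6-ol | O[C@H]1[C@@H](C(C)=C)CC/C(C)=C/CC[C@@]2(C)O[C@H]12 | intermediate
8 | (4R,5R,6S,7R)-4,5-epoxygermacr-1(10)E-en-6-ol | O[C@H]1[C@@H](C(C)C)CC/C(C)=C/CC[C@@]2(C)O[C@H]12 | intermediate
9 | (4R,5R,6S,7R)-4,5-epoxygermacr-1(10)E-en-6-yl acetate | CC(=O)O[C@H]1[C@@H](C(C)C)CC/C(C)=C/CC[C@@]2(C)O[C@H]12 | intermediate
10 | (6S,7R)-germacra-1(10)E,4E-dien-6-yl acetate | CC(=O)O[C@@H]1/C=C(C)/CC/C=C(C)/CC[C@@H]1C(C)C | intermediate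
11 | austradiol acetate | CC(=O)O[C@H]1[C@@H](C(C)C)CC[C@@]2(C)[C@H](Br)CC[C@@](C)(O)[C@H]12 | target

Total step count: 9. Longest linear sequence: 9 steps.

**Steps most likely to fail**

Step 5. Oligomerisation may compete with closure of the ten-membered ring. Facial selectivity at C7 may also be poor if the closed transition state runs through the other form of the fluxional allylzinc. The fallback sets out from 4 and comes back at 7, and gives up the closed transition state for an open one.
- Compound 4 is stannylated at C12 with hexabutyldistannane and Pd(PPh3)4 (cat.) in THF to (2R,3R,6E,10E)-2,3-epoxy-3,7,11-trimethyl-12-(tributylstannyl)dodeca-6,10-dien-1-ol F1.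
- This is oxidised with SO3·pyridine, DMSO and Et3N to the corresponding stannyl epoxy aldehyde F2.
- MgBr2·OEt2 in CH2Cl2 at low temperature and high dilution chelates the aldehyde and epoxide oxygens, which keeps the hydroxyl syn to the epoxide oxygen.
- It triggers an SE2' addition through an open antiperiplanar transition state. This reaction type gives the syn homoallylic alcohol, here hydroxyl and isopropenyl cis on the ring, whatever the geometry of the allylstannane.

Step 9. The C4 cation may lose a proton instead of taking up water, or simple bromohydrin formation at C1=C10 may occur without C–C bond formation. The fallback sets out from 10 and comes back at 11, and splits the event into ring formation and hydration.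
- 2,4,4,6-Tetrabromocyclohexa-2,5-dienone in MeNO2 without a nucleophile should give, by the same transannular closure and proton loss, 1β-bromoeudesm-4(15)-en-6α-yl acetate F3 together with 1β-bromoeudesm-3-en-6α-yl acetate F4.
- Both are submitted to Mukaiyama hydration (Co(acac)2, PhSiH3, O2, THF) and converge on the same C4 radical.
- This radical is trapped by O2 on the α face, opposite the axial C10 methyl, to give the equatorial 4-OH.

Step 8. The Lewis-acidic tungsten species may trigger transannular opening of the epoxide by the C1=C10 alkene, or the alkene geometry may erode. The fallback sets out from 9 and comes back at 10. The oxygen is abstracted from the outside by an electrophilic rhodium carbenoid (Rh2(OAc)4 cat., dimethyl diazomalonate, warm CH2Cl2) through an oxonium ylide that fragments with retention of geometry. This avoids both the low-valent metal and the Lewis acid. No new compound arises on this way (F0).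

**Further compounds**
F1 | step 5 | (2R,3R,6E,10E)-2,3-epoxy-3,7,11-trimethyl-12-(tributylstannyl)dodeca-6,10-dien-1-ol | CCCC[Sn](CCCC)(CCCC)C/C(C)=C/CC/C(C)=C/CC[C@@]1(C)O[C@@H]1CO
F2 | step 5 | (2S,3R,6E,10E)-2,3-epoxy-3,7,11-trimethyl-12-(tributylstannyl)dodeca-6,10-dienal | CCCC[Sn](CCCC)(CCCC)C/C(C)=C/CC/C(C)=C/CC[C@@]1(C)O[C@@H]1C=O
F3 | step 9 | 1β-bromoeudesm-4(15)-en-6α-yl acetate | CC(=O)O[C@H]1[C@@H](C(C)C)CC[C@@]2(C)[C@H](Br)CCC(=C)[C@H]12
F4 | step 9 | 1β-bromoeudesm-3-en-6α-yl acetate | CC(=O)O[C@H]1[C@@H](C(C)C)CC[C@@]2(C)[C@H](Br)CC=C(C)[C@H]12
F0 | step 8 | none | none
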